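**Plan**

Atom labels: ring C1 (bears =CMe2), C2, C3, C4 (CHMe), C5 (quaternary), C6 (CH). The acid chain C7–C9 sits on C6. C10 is the CH2 between C5 and indole C3.
Cuts: first the ring bond C5–C6 together with one C10–H. Then C6–C1 (carbonyl-ene), C10–C3 of indole (acylation) and C5–CH3 (enolate methylation). This leaves (R)-citronellic acid, indole, methyl 4-oxobutanoate and MeI, which supply all 23 carbons.
Enabling feature: C5–C6 lies between C10, where the indole ring stabilises a cation, and C1=CMe2, the remnant of an allyl cation C6–C1–CMe2. C6 is also the γ-carbon of the acid C9, so the acid can serve as leaving group in the form of a temporary γ-lactone.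
Forward order: the indole rings are bought and the chain is assembled linearly. The cyclohexane is the only skeletal ring that is closed, and it is closed last (step 8). Helpers are the γ-lactone and the C5=C10 alkene (both consumed in step 8) and N-tosyl (removed in step 9).
Stereochemistry: C4 comes from (R)-citronellic acid. C5 and C6 are set together in the chair transition state of step 8 under control of C4.

Key step: step 8

Assumption: compounds 3–16 are carried as epimer mixtures at the transient centres (C5, C1, C6, C10). All of these are erased or reset by step 8, so only C4 is drawn with configuration.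

Step 1
Reactants: 1 (R)-citronellic acid
Product: 3 (3R)-2,3,7-trimethyloct-6-enoic acid, via dilithium enediolate 2 (not isolated)
Conditions: LiN(iPr)2 (2.2 equiv), THF, −78 to 0 °C; MeI, −78 °C to rt; aq HCl
Reagents that add atoms: iodomethane CI
Why: Alkylation of a carboxylic acid dianion: the enediolate is methylated at C5 without facial control, which does not matter because C5 becomes sp2 in step 7, and C4 is not touched.

Step 2
Reactants: 3 (3R)-2,3,7-trimethyloct-6-enoic acid; 4 indole
Product: 8 (3R)-1-(1H-indol-3-yl)-2,3,7-trimethyloct-6-en-1-one, via acid chloride 5 (not isolated), via indol-1-ylmagnesium bromide 6 (not isolated), via indol-1-ylzinc chloride 7 (not isolated)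
Conditions: 3, (COCl)2, cat. DMF, CH2Cl2, 0 °C to rt, concentrate; separately 4, EtMgBr, Et2O/CH2Cl2, 0 °C, then ZnCl2; add 5, 0 °C to rt
Reagents that add atoms: none
Why: Acid chloride formation followed by C3-selective Friedel–Crafts-type acylation of an N-metalated indole, which avoids strong Lewis acids that would cyclise the acid chloride onto the C1=CMe2 alkene; no stereocentre is formed.

Step 3
Reactants: 8 (3R)-1-(1H-indol-3-yl)-2,3,7-trimethyloct-6-en-1-one; 9 methyl 4-oxobutanoate
Product: 11 5-[(6R)-8-(1H-indol-3-yl)-2,6,7-trimethyl-8-oxooct-1-en-3-yl]oxolan-2-one, via ene adduct hydroxy ester 10 (not isolated)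
Conditions: 9 (1.5 equiv), Me2AlCl (4 equiv), CH2Cl2, −78 to −20 °C; aq HCl; cat. PPTS, CH2Cl2, rt
Reagents that add atoms: none
Why: Me2AlCl-promoted intermolecular carbonyl-ene reaction: the trisubstituted alkene bonds through its less substituted carbon C1 to the aldehyde carbon (C6) and gives up a methyl hydrogen, the γ-hydroxy ester then lactonises, the N-aluminated vinylogous amide is too poor an enophile to compete, and the new centres C1 and C6 form unselectively because both are erased later (steps 5 and 8).

Step 4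
Reactants: 11 isopropenyl lactone (NH)
Product: 12 5-[(6R)-2,6,7-trimethyl-8-oxo-8-(1-tosylindol-3-yl)oct-1-en-3-yl]oxolan-2-one
Conditions: TsCl, Et3N, cat. DMAP, CH2Cl2, rt
Reagents that add atoms: p-toluenesulfonyl chloride Cc1ccc(cc1)S(=O)(=O)Cl
Why: N-Sulfonylation of the acidic NH of a 3-acylindole; the tosyl group tames the indole nucleus for steps 7 and 8 and makes the ketone reducible; no stereocentre is formed.

Step 5
Reactants: 12 N-tosyl isopropenyl lactone
Product: 13 5-[(6R)-2,6,7-trimethyl-8-oxo-8-(1-tosylindol-3-yl)oct-2-en-3-yl]oxolan-2-one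
Conditions: chloro[N,N'-bis(3,5-di-tert-butylsalicylidene)ethane-1,2-diaminato]cobalt (3 mol %), PhSiH3 (6 mol %), benzene, rt
Reagents that add atoms: none
Why: Cobalt hydride hydrogen-atom-transfer (MHAT) alkene isomerisation by one position: reversible H-atom addition to the =CH2 terminus gives the tertiary radical at CMe2, and H-atom abstraction from C1–H gives the tetrasubstituted alkene, which is too hindered to re-enter the cycle, so C1 loses its centre and the C6–O bond becomes allylic.

Step 6
Reactants: 13 N-tosyl allylic lactone ketone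
Product: 14 5-[(6R)-8-hydroxy-2,6,7-trimethyl-8-(1-tosylindol-3-yl)oct-2-en-3-yl]oxolan-2-one
Conditions: NaBH4, CeCl3·7H2O, MeOH/THF, −20 to 0 °C
Reagents that add atoms: none
Why: Luche-type 1,2-reduction of the aryl ketone, which is faster than attack on the γ-lactone; the C10 carbinol centre forms unselectively and is erased in step 7.

Step 7
Reactants: 14 indolyl carbinol
Product: 16 5-[(6R,7E)-2,6,7-trimethyl-8-(1-tosylindol-3-yl)octa-2,7-dien-3-yl]oxolan-2-one, via C10 mesylate 15 (not isolated)
Conditions: MsCl, Et3N (4 equiv), CH2Cl2, 0 °C to reflux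
Reagents that add atoms: none
Why: Mesylation and E1-type elimination of the benzylic-type mesylate, whose only β-hydrogen is on C5, should give the conjugated alkene mainly as the more stable (E)-isomer with the indolyl group trans to the branched C4 substituent.

Step 8
Reactants: 16 (E)-alkenylindole allylic lactone
Product: 18 N-tosylsuaveolindole, via triethylsilyl ester 17 (not isolated)
Conditions: Et3SiH (3 equiv), Me3SiOTf (0.2 equiv), 2,6-di-tert-butylpyridine (0.05 equiv), CH2Cl2 (0.005 M), −78 to −40 °C; aq NaHCO3, then citric acid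
Reagents that add atoms: none
Why: Proposed new method: Me3SiOTf silylates the lactone carbonyl and the allylic C6–O bond ionises to the tetraalkylallyl cation C6–C1–CMe2 with the acid set free as its silyl ester, C5 of the (E)-alkenylindole attacks C6, and the indol-3-ylmethyl cation at C10, which has no hydrogen on C5 to lose, takes hydride from Et3SiH, which passes Et3Si+ on to the next lactone. The closest known reaction types are the allyl-cation-initiated cation–olefin cyclisation ended by an aryl-substituted alkene and the ionic hydrogenation of benzylic cations with silanes. The cyclohexane closes 6-exo-trig at the C5=C10 alkene and 6-endo-trig at the C6=C1 part of the cation; attack at CMe2 would need an eight-membered ring, so ring size fixes the regiochemistry and C1=CMe2 is the only alkene that can result. C6: the cation is planar, so both lactone epimers converge, and it keeps the C7 chain syn to C2 and away from CMe2 (allylic 1,3-strain), which places the chain axial in the chair and anti to C10. C5: with the C4 methyl equatorial (an axial one would meet the axial chain in a 1,3-diaxial contact) and the vinylic hydrogen of the (E)-alkene facing C4, the flat sp2 carbon C10 takes the crowded axial site over the allyl face and the tetrahedral C5 methyl the equatorial one, so C10 ends cis to the C4 methyl and trans to the chain, as in the target. The step needs ring closure to outrun hydride capture and proton loss of the allyl cation and needs a silent indole nucleus: the six-membered intramolecular attack at high dilution secures the first, and the N-tosyl group, which blocks attack through C2 and N yet leaves enough donor power to stabilise C10, secures the second.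

Step 9
Reactants: 18 N-tosylsuaveolindole
Product: 19 suaveolindole
Conditions: KOH, MeOH/THF/H2O, 65 °C; aq HCl to pH 4
Reagents that add atoms: none
Why: Hydrolytic cleavage of the N-sulfonyl group of an indole with hydroxide; the alkene, the acid (as carboxylate) and the three stereocentres, none of which is enolisable, are inert.

**Compound list**

1 | (R)-citronellic acid, (3R)-3,7-dimethyloct-6-enoic acid | CC(C)=CCC[C@@H](C)CC(=O)O | starting material
2 | dilithium enediolate of 1 | CC(C)=CCC[C@@H](C)C=C([O-])[O-].[Li+].[Li+] | intermediate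
3 | (3R)-2,3,7-trimethyloct-6-enoic acid (C2 epimers) | CC(C)=CCC[C@@H](C)C(C)C(=O)O | intermediate
4 | indole | c1ccc2[nH]ccc2c1 | starting material
5 | (3R)-2,3,7-trimethyloct-6-enoyl chloride | CC(C)=CCC[C@@H](C)C(C)C(=O)Cl | intermediate
6 | indol-1-ylmagnesium bromide | Br[Mg]n1ccc2ccccc12 | intermediate
7 | indol-1-ylzinc chloride | Cl[Zn]n1ccc2ccccc12 | intermediate
8 | (3R)-1-(1H-indol-3-yl)-2,3,7-trimethyloct-6-en-1-one | CC(C)=CCC[C@@H](C)C(C)C(=O)c1c[nH]c2ccccc12 | intermediate
9 | methyl 4-oxobutanoate | COC(=O)CCC=O | starting material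
10 | methyl (8R)-4-hydroxy-10-(1H-indol-3-yl)-8,9-dimethyl-10-oxo-5-(prop-1-en-2-yl)decanoate | C=C(C)C(CC[C@@H](C)C(C)C(=O)c1c[nH]c2ccccc12)C(O)CCC(=O)OC | intermediate
11 | 5-[(6R)-8-(1H-indol-3-yl)-2,6,7-trimethyl-8-oxooct-1-en-3-yl]oxolan-2-one | C=C(C)C(CC[C@@H](C)C(C)C(=O)c1c[nH]c2ccccc12)C1CCC(=O)O1 | intermediate
12 | 5-[(6R)-2,6,7-trimethyl-8-oxo-8-(1-tosylindol-3-yl)oct-1-en-3-yl]oxolan-2-one | C=C(C)C(CC[C@@H](C)C(C)C(=O)c1cn(S(=O)(=O)c2ccc(C)cc2)c2ccccc12)C1CCC(=O)O1 | intermediate
13 | 5-[(6R)-2,6,7-trimethyl-8-oxo-8-(1-tosylindol-3-yl)oct-2-en-3-yl]oxolan-2-one | CC(C)=C(CC[C@@H](C)C(C)C(=O)c1cn(S(=O)(=O)c2ccc(C)cc2)c2ccccc12)C1CCC(=O)O1 | intermediate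
14 | 5-[(6R)-8-hydroxy-2,6,7-trimethyl-8-(1-tosylindol-3-yl)oct-2-en-3-yl]oxolan-2-one | CC(C)=C(CC[C@@H](C)C(C)C(O)c1cn(S(=O)(=O)c2ccc(C)cc2)c2ccccc12)C1CCC(=O)O1 | intermediate
15 | C10 methanesulfonate of 14 | CC(C)=C(CC[C@@H](C)C(C)C(OS(C)(=O)=O)c1cn(S(=O)(=O)c2ccc(C)cc2)c2ccccc12)C1CCC(=O)O1 | intermediate
16 | 5-[(6R,7E)-2,6,7-trimethyl-8-(1-tosylindol-3-yl)octa-2,7-dien-3-yl]oxolan-2-one | CC(C)=C(CC[C@@H](C)/C(C)=C/c1cn(S(=O)(=O)c2ccc(C)cc2)c2ccccc12)C1CCC(=O)O1 | intermediate
17 | triethylsilyl ester of 18 | CC(C)=C1CC[C@@H](C)[C@@](C)(Cc2cn(S(=O)(=O)c3ccc(C)cc3)c3ccccc23)[C@@H]1CCC(=O)O[Si](CC)(CC)CC | intermediate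
18 | N-tosylsuaveolindole, 3-[(1S,2R,3R)-2,3-dimethyl-6-(propan-2-ylidene)-2-[(1-tosylindol-3-yl)methyl]cyclohexyl]propanoic acid | CC(C)=C1CC[C@@H](C)[C@@](C)(Cc2cn(S(=O)(=O)c3ccc(C)cc3)c3ccccc23)[C@@H]1CCC(=O)O | intermediate
19 | suaveolindole, 3-[(1S,2R,3R)-2-(1H-indol-3-ylmethyl)-2,3-dimethyl-6-(propan-2-ylidene)cyclohexyl]propanoic acid | CC(C)=C1CC[C@@H](C)[C@@](C)(Cc2c[nH]c3ccccc23)[C@@H]1CCC(=O)O | target

Total step count: 9. Longest linear sequence: 9 (from 1).

**Steps most likely to fail**

**Step 8 (bears the label).**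
- What may go wrong: hydride capture or proton loss of the allyl cation before ring closure; a 1,2-shift in the neopentyl-type C10 cation before hydride arrives; poor facial selectivity at C5, made worse by any (Z)-alkene carried in.
- Fallback, from 3 back to 19: the same C5–C6 bond is closed by known enamine/π-allylpalladium chemistry, and the indole is attached afterwards.
- LiAlH4 reduction of 3 should give (3R)-2,3,7-trimethyloct-6-en-1-ol F1.
- The Me2AlCl carbonyl-ene reaction with 9 and lactonisation, as in step 3, should give 5-[(6R)-8-hydroxy-2,6,7-trimethyloct-1-en-3-yl]oxolan-2-one F2.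
- The cobalt hydride isomerisation of step 5 should give 5-[(6R)-8-hydroxy-2,6,7-trimethyloct-2-en-3-yl]oxolan-2-one F3.
- Dess–Martin oxidation should give (3R)-2,3,7-trimethyl-6-(5-oxooxolan-2-yl)oct-6-enal F4.
- With Pd(PPh3)4 and pyrrolidine (Tsuji–Trost cyclisation of an enamine, with the vinyl lactone as allyl donor to zerovalent palladium), F4 should close to 3-[2-formyl-2,3-dimethyl-6-(propan-2-ylidene)cyclohexyl]propanoic acid F5. F5 has the ring configuration of 19.
- Reagent 6 (3 equiv) adds to the aldehyde to give the indol-3-yl carbinol acid F6.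
- NaBH4 in hot 2-propanol removes the hydroxyl through the 3-alkylidene-3H-indole to give 19.

**Step 5.**
- What may go wrong: stalling of the hydrogen-atom abstraction at the hindered C1–H, so that the isopropenyl isomer persists, or net reduction of the alkene.
- Fallback, from 12 back to 13: an ionic addition–elimination replaces the radical isomerisation.
- Markovnikov addition of HCl (Et2O, 0 °C) should give the tertiary chloride 5-[(6R)-2-chloro-2,6,7-trimethyl-8-oxo-8-(1-tosylindol-3-yl)octan-3-yl]oxolan-2-one F7.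
- E1-type dehydrochlorination (LiBr, Li2CO3, DMF, 90 °C) should give the Zaitsev alkene 13.

**Step 3.**
- What may go wrong: methyl transfer from aluminium to the aldehyde, oligomerisation of the aldehyde, or chloride capture of the developing cation instead of the ene pathway.
- Fallback, from 3 back to 13 (it also bypasses step 5): C1 is made a vinyl nucleophile.
- Br2 addition to 3 should give (3R)-6,7-dibromo-2,3,7-trimethyloctanoic acid F8.
- Dehydrobromination with DBU should give (3R)-6-bromo-2,3,7-trimethyloct-6-enoic acid F9.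
- t-BuLi (3 equiv, −78 °C) and then 9 should give, after 1,2-addition and lactonisation, (3R)-2,3,7-trimethyl-6-(5-oxooxolan-2-yl)oct-6-enoic acid F10.
- Conversion to the acid chloride and acylation of 7, as in step 2, should give the NH allylic lactone ketone 5-[(6R)-8-(1H-indol-3-yl)-2,6,7-trimethyl-8-oxooct-2-en-3-yl]oxolan-2-one F11.
- Tosylation as in step 4 gives 13.

Further compounds
F1 | step 8 | (3R)-2,3,7-trimethyloct-6-en-1-ol | CC(C)=CCC[C@@H](C)C(C)CO
F2 | step 8 | 5-[(6R)-8-hydroxy-2,6,7-trimethyloct-1-en-3-yl]oxolan-2-one | C=C(C)C(CC[C@@H](C)C(C)CO)C1CCC(=O)O1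
F3 | step 8 | 5-[(6R)-8-hydroxy-2,6,7-trimethyloct-2-en-3-yl]oxolan-2-one | CC(C)=C(CC[C@@H](C)C(C)CO)C1CCC(=O)O1
F4 | step 8 | (3R)-2,3,7-trimethyl-6-(5-oxooxolan-2-yl)oct-6-enal | CC(C)=C(CC[C@@H](C)C(C)C=O)C1CCC(=O)O1
F5 | step 8 | 3-[2-formyl-2,3-dimethyl-6-(propan-2-ylidene)cyclohexyl]propanoic acid, ring configuration as in 19 | CC(C)=C1CC[C@@H](C)[C@@](C)(C=O)[C@@H]1CCC(=O)O
F6 | step 8 | 3-[2-[hydroxy(1H-indol-3-yl)methyl]-2,3-dimethyl-6-(propan-2-ylidene)cyclohexyl]propanoic acid, ring configuration as in 19 | CC(C)=C1CC[C@@H](C)[C@@](C)(C(O)c2c[nH]c3ccccc23)[C@@H]1CCC(=O)O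
F7 | step 5 | 5-[(6R)-2-chloro-2,6,7-trimethyl-8-oxo-8-(1-tosylindol-3-yl)octan-3-yl]oxolan-2-one | CC(C)(Cl)C(CC[C@@H](C)C(C)C(=O)c1cn(S(=O)(=O)c2ccc(C)cc2)c2ccccc12)C1CCC(=O)O1
F8 | step 3 | (3R)-6,7-dibromo-2,3,7-trimethyloctanoic acid | CC(C)(Br)C(Br)CC[C@@H](C)C(C)C(=O)O
F9 | step 3 | (3R)-6-bromo-2,3,7-trimethyloct-6-enoic acid | CC(C)=C(Br)CC[C@@H](C)C(C)C(=O)O
F10 | step 3 | (3R)-2,3,7-trimethyl-6-(5-oxooxolan-2-yl)oct-6-enoic acid | CC(C)=C(CC[C@@H](C)C(C)C(=O)O)C1CCC(=O)O1
F11 | step 3 | 5-[(6R)-8-(1H-indol-3-yl)-2,6,7-trimethyl-8-oxooct-2-en-3-yl]oxolan-2-one | CC(C)=C(CC[C@@H](C)C(C)C(=O)c1c[nH]c2ccccc12)C1CCC(=O)O1
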